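Amounts first: larch takes 0.25 M of substrate, 0.275 M of reagent and 50 mM of free catalyst, and ash takes 800 mM of free catalyst.

all flasks: substrate 0.25 M; reagent 0.275 M; time 2.5 h

|  | free catalyst |
|---|---|
| larch | 50 mM |
| elm | 100 mM |
| oak | 200 mM |
| birch | 400 mM |
| ash | 800 mM |

    substrate + free catalyst ⇌ catalyst intermediate A (K1 = 3.2 L mol⁻¹, k1 = 2.9 L mol⁻¹ min⁻¹)
    reagent + catalyst intermediate A → catalyst intermediate B (k2 = 1.3 L mol⁻¹ min⁻¹)
    catalyst intermediate B ⇌ catalyst intermediate C (K3 = 16, k3 = 0.29 min⁻¹)
    catalyst intermediate C ⇌ free catalyst + product (K4 = 0.29 M, k4 = 26 min⁻¹)
    2 catalyst intermediate C → spent catalyst (k5 = 11 L mol⁻¹ min⁻¹)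

- percentages count the substrate that a species holds: one spent catalyst counts as two
- where a step has two of a species, its rate is k times that concentration squared, and two are used at each turn
- "hardly changes" means that all values lie within two and a half points (for a concentration: within two and a half percent of the largest)
- run time (larch): 2.5 h

1. amount of product at the end, in percent of the substrate charged for larch, elm, oak, birch, ash, in this order
2. how that number moves from the first to the last of them (rises, then falls / falls, then rises / hardly changes / falls all the way / rises all the way)

Write F, P and X for the concentrations of free catalyst, product and catalyst intermediate C.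

1. At the start of larch, each free catalyst has 0.80 of catalyst intermediate A beside it, and catalyst intermediate B adds 0.986. The reagent step, the making rate J, therefore opens at 5.13 mM min⁻¹. At that pace the substrate of larch lasts 48.7 min, shorter than the run.

2. The first slowing is dilution. With half of the substrate of larch turned to product and the catalyst intact, catalyst intermediate C stands at 0.431 per free catalyst, as the next step shows, so J is 1.86 mM min⁻¹, a factor 2.76 down. The mean of the two rates, 3.49 mM min⁻¹, reaches that point in 35.8 min.

3. The second slowing is the catalyst's death. Release of product is much faster than the feed of catalyst intermediate C, so that step stands as a pre-equilibrium, X = F·P/0.29 M. The loss of catalyst, the drain D, is then κ times the square of F·y, where y is the product as a fraction of the substrate charged and κ = 16.3 L mol⁻¹ min⁻¹ is the drain constant, twice the loss constant times the square of the substrate charge over the release constant.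

4. Halfway through larch, with catalyst intermediate C counted in the balance, F is 23.8 mM if the catalyst is intact, so D reaches 2.32 mM min⁻¹, more than J. Along a straight rise of P, the mean of D is a third of that, not the quarter that the square of the mean gives. D also falls with the square of the catalyst left, so by this estimate larch keeps 64.4% of its charge over that stretch. This reckoning commits larch to a little under half.

5. Elm holds twice the catalyst of larch, so at equal P and equal split D/J is twice as large. With its whole charge as spent catalyst, oak holds 80.0% of the substrate, leaving at most 20.0%. Birch holds more catalyst than substrate. The row falls all the way.

The forecast gives 40%, 33%, 17%, 1% and 0.1%, and says the row falls all the way, on this ground: “the second-order loss of C to spent catalyst then locks up substrate roughly one for one with the catalyst charged”. For larch, the reckoning stands above it.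

The flasks end at 46.9%, 37.6%, 16.1%, 1.65% and 0.305%: the row falls all the way. With the way back of release left out, ash gives 99.6%. At the end of larch, κ gives a drain of 0.0704 mM min⁻¹, against a making rate of 0.158 mM min⁻¹. At the end of ash, the drain is 0.0461 mM min⁻¹, against a making rate of 0.0231 mM min⁻¹. After 25.0 h, larch holds 56.5% of product and ash 0.0115%.

(Its constants are assumed, and the outcome is calculated.)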